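A closed, stirred, isothermal vessel holds a racemate of the two substrates, reagent and a single-handed free catalyst.

| setting | Monday's | Tuesday's | flask |
|---|---|---|---|
| left-handed substrate | 0.010 M | 0.010 M | 0.010 M |
| right-handed substrate | 0.010 M | 0.010 M | 0.010 M |
| reagent | 1 equiv | 1 equiv | 1.00 equiv |
| free catalyst | 0.034 mol% | 0.075 mol% | 0.05 mol% |
| remark | run made earlier | run made earlier |  |
| time |  |  | 80 min |

- Monday's (time / min: left-handed product / %, right-handed product / %): 12.0: 6.1, 0; 25.0: 8.5, 0.6; 40.0: 14.1, 0; 50.0: 15.2, 1.1; 60.0: 18.4, 0; 80.0: 20.3, 0
- Tuesday's (time / min: left-handed product / %, right-handed product / %): 6.00: 4.1, 0; 10.0: 8.7, 0.1; 20.0: 14.1, 0; 30.0: 17.6, 1.4; 50.0: 26.7, 2.0; 80.0: 35.4, 1.2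

(each reading ± 1 percentage point)

- free catalyst is single-handed; left-handed substrate and right-handed substrate are mirror images of each other, charged as a racemate, each of them at the stated concentration
- an excess is below zero if the other one leads

- excess of left-handed product over right-handed product in the product at 8.0 min
- excess of left-handed product over right-handed product in the product at 80 min
- part of the left-handed substrate and right-handed substrate charged together that has reacted at 80 min

Does the rate hold steady? In Tuesday's run, a straight line from the origin through the left-handed product at 30.0 min reaches 46.9% at 80.0 min, but the reading there is 35.4%, so the rate falls.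

What does it follow? Each product molecule takes one reagent, and the reagent charged covers a fraction 0.5 of the substrates. Reckoned on the reagent left, Tuesday's first-order constant k is 0.0145 min⁻¹ at 30.0 min and 0.0154 min⁻¹ at 80.0 min, so a pseudo-first-order fall fits Tuesday's run. Reagent and left-handed substrate are charged equally, so these readings cannot separate them; this reckoning chooses reagent.

Does k follow the catalyst? Monday's k is 0.00651 min⁻¹, so Tuesday's is 2.37 times Monday's for 2.21 times the loading. Scaling the mean k per loading to this flask gives 0.00992 min⁻¹. That makes 69.9 min the reagent half-life, the time in which the flask uses half of the reagent in hand. This reckoning then gives 27.4% reacted at 80 min.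

Right-handed product reads 1.2% at the end of Tuesday's run, against a scatter of 1 percentage point, so that reading's excess of 93.4% is poorly resolved.

The forecast gives an excess of 95% at 8.0 min and 93% at 80 min, with 29% reacted, above this reckoning's 27.4%, and says: “Right-handed product is near noise”.

The flask gives an excess of 99.3% at 8.0 min and 99.2% at 80 min, with 28.4% reacted and right-handed product at 0.117% at that time.

    free catalyst + left-handed substrate ⇌ catalyst intermediate A (K = 742 M⁻¹, k = 1070 M⁻¹ s⁻¹)
    free catalyst + right-handed substrate ⇌ catalyst intermediate B (K = 44.0 M⁻¹, k = 299 M⁻¹ s⁻¹)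
    reagent + catalyst intermediate A → free catalyst + left-handed product (k = 47.7 M⁻¹ s⁻¹)
    reagent + catalyst intermediate B → free catalyst + right-handed product (k = 2.16 M⁻¹ s⁻¹)
    left-handed substrate ⇌ right-handed substrate (k = 1.60 × 10⁻⁴ s⁻¹)
    free catalyst → spent catalyst (k = 6.95 × 10⁻⁵ s⁻¹)
    free catalyst ⇌ dormant form (K = 0.858, k = 3.50 × 10⁻⁵ s⁻¹)

In the flask at 30.3 min, catalyst intermediate A, the resting state, falls back 4.2 times faster than it goes on. The reagent half-life of 69.9 min reckons 45.2% of the reagent charge left at 80 min, where the flask holds 43%, and 6.85% reacted for the neighbour flask charged with 0.250 equiv, which gives 7.51%.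

(All runs were generated by integration for substances that don't exist.)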